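## Retrosynthetic overview

1. Xestin A ⇒ acyclic (2E,4Z)-6-hydroperoxy-6-methoxy dienoate. The O2–C3 bond comes from a catalyst-controlled 6-exo peroxy-Michael closure that sets 3R. C6 is then set by anomeric (thermodynamic) ketal equilibration in MeOH.
2. Hydroperoxy ketal ⇒ (2E,4Z)-6-oxodienoate + H2O2 + MeOH (perketalisation).
3. Key C2–C3 disconnection of the dissonant C1/C6 1,6-dicarbonyl ⇒ a 2-alkylfuran plus the rhodium carbenoid from methyl diazoacetate. The furan is a donor at C5 (the masked γ-carbon of the C6 ketone). In the carbenoid the ester α-carbon is inverted to an acceptor, an enolonium-type a2 synthon.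
4. 2-Alkylfuran ⇒ furan + 1,12-dibromododecane + sorbyl acetate (lithiation/alkylation, then copper-catalysed Grignard coupling).
5. Ring order: the purchased furan ring is opened in the key step and hands on its cis C=C. The 1,2-dioxine, the only ring of the target, is formed last.

The facial sense of the catalyst in step 6 is not asserted. Whichever pseudoenantiomeric squaramide proves to set 3R is used.

## Route

**Step 1**
Reactants: 1 furan; 2 1,12-dibromododecane
Product: 4 2-(12-bromododecyl)furan, via 2-furyllithium 3 (not isolated)
Conditions: 1 (1.1 equiv), n-BuLi (1.0 equiv), THF, 0 °C, 1 h; then added to 2 (3 equiv), THF, 0 °C to rt, 12 h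
Reagents that add atoms: none
Why: α-Lithiation of furan followed by SN2 alkylation of the 2-furyllithium is standard chemistry, a threefold excess of the dibromide (recovered) suppresses double alkylation, and no stereocentre is created.

**Step 2**
Reactants: 4 2-(12-bromododecyl)furan; 5 (2E,4E)-hexa-2,4-dien-1-yl acetate (sorbyl acetate)
Product: 7 2-[(14E,16E)-octadeca-14,16-dien-1-yl]furan, via 12-(furan-2-yl)dodecylmagnesium bromide 6 (not isolated)
Conditions: Mg (1.3 equiv), I2 (crystal), THF, 45 °C; then 5 (1.0 equiv), Li2CuCl4 (2 mol %), THF, −20 to 0 °C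
Reagents that add atoms: none
Why: Kochi-type copper-catalysed cross-coupling of a primary Grignard reagent with an allylic acetate, which for sorbyl acetate takes place at the acetate-bearing carbon (SN2, not SN2') with retention of the E,E-diene as in conjugated-diene pheromone syntheses, while the furan is inert to RMgBr.

**Step 3**
Reactants: 8 glycine methyl ester hydrochloride
Product: 9 methyl diazoacetate
Conditions: NaNO2 (1.2 equiv), H2SO4 (5 mol %), CH2Cl2/H2O, −5 °C; NaHCO3 wash, dried, kept as a ca. 1 M CH2Cl2 solution
Reagents that add atoms: sodium nitrite, [Na+].[O-]N=O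
Why: Diazotisation of an α-amino ester, in which nitrosation of the amine and loss of water stop at the ester-stabilised diazo compound, which is extracted into CH2Cl2 as it forms and used without distillation.

**Step 4 (key step)**
Reactants: 7 2-[(14E,16E)-octadeca-14,16-dien-1-yl]furan; 9 methyl diazoacetate
Product: 12 methyl (2E,4Z,20E,22E)-6-oxotetracosa-2,4,20,22-tetraenoate, via rhodium carbenoid Rh2(OAc)4=CHCO2Me 10 (not isolated), via exo-2-oxabicyclo[3.1.0]hex-3-ene cyclopropane 11 (not isolated)
Conditions: 7 (1.3 equiv, excess recovered), Rh2(OAc)4 (1 mol %), CH2Cl2, rt, dark; 9 (1.0 equiv) by syringe pump over 8 h; quick filtration through deactivated silica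
Reagents that add atoms: none
Why: Rhodium-carbenoid furan ring opening (cyclopropanation of the less substituted furan double bond, then electrocyclic opening of the donor–acceptor cyclopropane): loss of N2 turns the ester α-carbon, normally a donor, into an electrophilic enolonium-type a2 centre that is attacked by the free C5 of the 2-alkylfuran, itself the masked donor γ-carbon of the C6-ketone dienolate, so the dissonant C1/C6 1,6-dicarbonyl array is made in one C–C bond-forming step, the cis geometry of the ring is handed on as the 4Z alkene needed for ring closure, and the furan (far more nucleophilic than an internal E,E-dialkyldiene, which is also a sterically poor carbenoid acceptor) is attacked selectively when 9 is the limiting, slowly added partner.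

**Step 5**
Reactants: 12 methyl (2E,4Z,20E,22E)-6-oxotetracosa-2,4,20,22-tetraenoate
Product: 13 methyl (2E,4Z,20E,22E)-6-hydroperoxy-6-methoxytetracosa-2,4,20,22-tetraenoate (racemic at C6)
Conditions: urea·H2O2 (5 equiv), Sc(OTf)3 (10 mol %), MeOH, 0 °C, dark, 2–4 h
Reagents that add atoms: urea–hydrogen peroxide, NC(N)=O.OO (gives the OOH group); methanol, CO (gives the OMe group)
Why: Lewis-acid-catalysed perketalisation (ketone to α-methoxy hydroperoxide through the methoxy oxocarbenium ion), a reaction known for 6-oxo-2-enoates, is driven by the high carbonyl affinity of H2O2, masks the enone so that no conjugate addition at C4 can occur later, leaves enoate, side-chain diene and 4Z alkene untouched at 0 °C in the dark, and gives C6 as a racemate that is corrected in step 6.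

**Step 6**
Reactants: 13 methyl (2E,4Z,20E,22E)-6-hydroperoxy-6-methoxytetracosa-2,4,20,22-tetraenoate
Product: 15 xestin A [methyl 2-{(3R,6R)-6-methoxy-6-[(14E,16E)-octadeca-14,16-dien-1-yl]-3,6-dihydro-1,2-dioxin-3-yl}acetate], via (3R,6S)-epimer of xestin A 14 (not isolated)
Conditions: 9-epi-quinidine- or 9-epi-quinine-derived N-[3,5-bis(trifluoromethyl)phenyl]squaramide (the pseudoenantiomer that leads to the 3R series, C32H28F6N4O3, 10 mol %), toluene, −20 °C, 48 h; then MeOH, p-TsOH·H2O (25 mol %), 0 °C to rt, 3 h; chromatography, any 14 left at equilibrium goes back into the same acid/MeOH treatment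
Reagents that add atoms: methanol, CO (exchanges with the C6 methoxy group when 14 is equilibrated to 15)
Why: Proposed new method: an enantioselective 6-exo-trig intramolecular peroxy-Michael addition in which the quinuclidine nitrogen deprotonates the acidic α-methoxy hydroperoxide while the squaramide N–H bonds hold the ester carbonyl, so that the peroxide oxygen is delivered to one face of C3 of the 2E-enoate and sets 3R under catalyst control in both C6 antipodes of 13 (the 4Z alkene holds OOH and C3 within bonding distance and, with the ketone masked, no other acceptor site can give a ring), after which acid in MeOH ionises only the C6 ketal and funnels 14 into 15, the anomerically favoured isomer with axial OMe cis to the pseudo-equatorial CH2CO2Me and a pseudo-equatorial alkyl chain, the closest known reaction types being the Et2NH-catalysed cyclisation of 6-hydroperoxy-6-methoxy-2-enoates to 3-methoxy-1,2-dioxanes, cinchona squaramide- or thiourea-catalysed asymmetric intramolecular oxa-Michael additions, and the acid-catalysed ketalisation and equilibration of related 3-alkoxy-3,6-dihydro-1,2-dioxines.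

## Compound list

1 | furan | c1ccoc1 | starting material
2 | 1,12-dibromododecane | BrCCCCCCCCCCCCBr | starting material
3 | 2-furyllithium | [Li]c1ccco1 | intermediate
4 | 2-(12-bromododecyl)furan | BrCCCCCCCCCCCCc1ccco1 | intermediate
5 | (2E,4E)-hexa-2,4-dien-1-yl acetate (sorbyl acetate) | C/C=C/C=C/COC(C)=O | starting material
6 | 12-(furan-2-yl)dodecylmagnesium bromide | Br[Mg]CCCCCCCCCCCCc1ccco1 | intermediate
7 | 2-[(14E,16E)-octadeca-14,16-dien-1-yl]furan | C/C=C/C=C/CCCCCCCCCCCCCc1ccco1 | intermediate
8 | glycine methyl ester hydrochloride | Cl.NCC(=O)OC | starting material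
9 | methyl diazoacetate | COC(=O)C=[N+]=[N-] | intermediate
10 | rhodium carbenoid Rh2(OAc)4=CHCO2Me (bridging acetates drawn as terminal ones) | COC(=O)C=[Rh](OC(C)=O)(OC(C)=O)[Rh](OC(C)=O)OC(C)=O | intermediate
11 | methyl 3-[(14E,16E)-octadeca-14,16-dien-1-yl]-2-oxabicyclo[3.1.0]hex-3-ene-6-carboxylate (exo ester, racemic, one enantiomer drawn) | COC(=O)[C@H]1[C@@H]2C=C(CCCCCCCCCCCCC/C=C/C=C/C)O[C@H]12 | intermediate
12 | methyl (2E,4Z,20E,22E)-6-oxotetracosa-2,4,20,22-tetraenoate | C/C=C/C=C/CCCCCCCCCCCCCC(=O)/C=C\C=C\C(=O)OC | intermediate
13 | methyl (2E,4Z,20E,22E)-6-hydroperoxy-6-methoxytetracosa-2,4,20,22-tetraenoate (racemic at C6) | C/C=C/C=C/CCCCCCCCCCCCCC(OC)(OO)/C=C\C=C\C(=O)OC | intermediate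
14 | methyl 2-{(3R,6S)-6-methoxy-6-[(14E,16E)-octadeca-14,16-dien-1-yl]-3,6-dihydro-1,2-dioxin-3-yl}acetate (C6 epimer) | C/C=C/C=C/CCCCCCCCCCCCC[C@@]1(OC)C=C[C@@H](CC(=O)OC)OO1 | intermediate
15 | xestin A, methyl 2-{(3R,6R)-6-methoxy-6-[(14E,16E)-octadeca-14,16-dien-1-yl]-3,6-dihydro-1,2-dioxin-3-yl}acetate | C/C=C/C=C/CCCCCCCCCCCCC[C@]1(OC)C=C[C@@H](CC(=O)OC)OO1 | target

## Step count and risks

Total step count: 6. Longest linear sequence: 5 (steps 1, 2, 4, 5, 6).

**Step 6 is the most likely to fail.**
- The enantioselective closure is new.
- One C6 antipode of 13 is mismatched with the catalyst.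
- The amine can slowly destroy the product by Kornblum–DeLaMare fragmentation.

The fallback sets out from 13 and comes back at 15. Compound 13 is closed with an achiral base (Et2NH, 20 mol %, CF3CH2OH, rt) and equilibrated with p-TsOH·H2O in MeOH. This gives 15 together with its antipode ent-xestin A F4. The trans pair, 14 and its antipode the (3S,6R)-epimer F5, is cut off and recycled through acid/MeOH.

The racemate is then resolved kinetically by a chiral-base-catalysed Kornblum–DeLaMare fragmentation, using 9-O-acetylcupreine (C21H24N2O3, 10 mol %) or its pseudoenantiomer 9-O-acetylcupreidine, CH2Cl2, rt, to about 55 % conversion. This reaction type is known for desymmetrising meso-1,2-dioxines by picking one of two enantiotopic C–H bonds. Only the (3S)-configured C3–H is removed, and F4 collapses to methyl (4Z,20E,22E)-3,6-dioxotetracosa-4,20,22-trienoate F6. Compound 15 is recovered unchanged. The same treatment can polish material of incomplete ee from the main route.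

**Step 4 is second.**
- The acceptor carbenoid may also cyclopropanate the side-chain diene or dimerise.
- The 4Z alkene isomerises easily.

The fallback sets out from 7 and comes back at 12, and gives up the carbenoid for oxidative furan opening plus olefination. Singlet oxygen (O2, 5,10,15,20-tetraphenylporphyrin C44H30N4, visible light, CH2Cl2, −78 °C) reacts with the furan orders of magnitude faster than with the acyclic diene. It gives the furan endoperoxide 1-[(14E,16E)-octadeca-14,16-dien-1-yl]-2,3,7-trioxabicyclo[2.2.1]hept-5-ene F1. Me2S reduces this at low temperature to (2Z,18E,20E)-4-oxodocosa-2,18,20-trienal F2. The aldehyde is trapped in the same flask with Ph3P=CHCO2Me (aldehyde-selective, E-selective Wittig reaction) to give 12.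

**Step 5 is third.** A conjugated Z-dienone is a poorer and more fragile partner for the three-component equilibrium than the saturated ketones for which it is known.

The fallback sets out from 12 and comes back at 13, and separates the two C–O bond formations. Water-free, irreversible ketalisation (HC(OMe)3, MeOH, pyridinium p-toluenesulfonate, 0 °C) gives methyl (2E,4Z,20E,22E)-6,6-dimethoxytetracosa-2,4,20,22-tetraenoate F3. One methoxy group of F3 is then exchanged by perhydrolysis with dry ethereal H2O2 (1.5 equiv) and H3PMo12O40 (2 mol %) in Et2O at 0 °C to give 13.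

## Further compounds

F1 | step 4 | 1-[(14E,16E)-octadeca-14,16-dien-1-yl]-2,3,7-trioxabicyclo[2.2.1]hept-5-ene (racemic, bridgeheads fixed by the bicycle) | C/C=C/C=C/CCCCCCCCCCCCCC12C=CC(OO1)O2
F2 | step 4 | (2Z,18E,20E)-4-oxodocosa-2,18,20-trienal | C/C=C/C=C/CCCCCCCCCCCCCC(=O)/C=C\C=O
F3 | step 5 | methyl (2E,4Z,20E,22E)-6,6-dimethoxytetracosa-2,4,20,22-tetraenoate | C/C=C/C=C/CCCCCCCCCCCCCC(OC)(OC)/C=C\C=C\C(=O)OC
F4 | step 6 | ent-xestin A, the (3S,6S)-enantiomer of 15 | C/C=C/C=C/CCCCCCCCCCCCC[C@@]1(OC)C=C[C@H](CC(=O)OC)OO1
F5 | step 6 | (3S,6R)-epimer, the enantiomer of 14 | C/C=C/C=C/CCCCCCCCCCCCC[C@]1(OC)C=C[C@H](CC(=O)OC)OO1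
F6 | step 6 | methyl (4Z,20E,22E)-3,6-dioxotetracosa-4,20,22-trienoate | C/C=C/C=C/CCCCCCCCCCCCCC(=O)/C=C\C(=O)CC(=O)OC
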